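Late in the runs D stands higher than a steady reaction of one L per D gives, so first ask how much L each reacted D costs.

| setting | noon | summer | midnight | eta | beta | alpha |
|---|---|---|---|---|---|---|
| D | 16 mM | 16 mM | 16 mM | 16 mM | 16 mM | 16 mM |
| L | 22 mM | 36 mM | 53 mM | 18.0 mM | 35.0 mM | 70.0 mM |
| remark | run made earlier | run made earlier | run made earlier |  |  |  |
| time |  |  |  | 50 min | 50 min | 50 min |

| run | time / min | D / % | E / % |
|---|---|---|---|
| noon | 8.00 | 84.1 | 15.7 |
| noon | 15.0 | 74.2 | 24.7 |
| noon | 20.0 | 69.7 | 30.5 |
| noon | 30.0 | 61.9 | 38.6 |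
| noon | 40.0 | 56.3 | 44.8 |
| summer | 3.00 | 89.6 | 10.4 |
| summer | 8.00 | 75.4 | 25.2 |
| summer | 15.0 | 62.2 | 37.7 |
| summer | 25.0 | 48.2 | 51.2 |
| summer | 40.0 | 37.0 | 63.5 |
| midnight | 3.00 | 84.4 | 15.1 |
| midnight | 5.00 | 76.8 | 24.2 |
| midnight | 10.0 | 59.9 | 39.2 |
| midnight | 20.0 | 40.0 | 59.8 |
| midnight | 40.0 | 20.3 | 79.5 |

(readings scatter by 0.5 percentage points)

- what was read earlier has a scatter of 0.5 percentage points, one standard deviation

1. part of the D that has reacted at the end, eta
2. part of the D that has reacted at the end, beta
3. part of the D that has reacted at the end, alpha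
4. what raising the concentration of L from its lowest to its highest value here does to the part of the D that has reacted (changes below 5 percentage points count as none) (it rises / it falls / no change)

Let n be the L lost per D reacted, and let the rate follow D times free L. Write a for the L charge minus n times the D charge, and Q for exp(a·K·t/D charge). The fraction of D left at time t is then a/(L charge·Q − n·D charge). Here K is the pseudo-first-order constant of D at 16 mM of free L.

Solve the noon run at both ends, its first and last readings. With n = 1, K falls from 0.0168 min⁻¹ to 0.0128 min⁻¹. With n = 3, it rises from 0.0195 min⁻¹ to 0.0384 min⁻¹. With n = 2, it reads 0.0180 min⁻¹, then 0.0174 min⁻¹.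

So my bracket takes each outer n with its starting K. For eta the reacted part comes out between 33.5% and 49.8%. For alpha it comes out between 89.9% and 95.4%.

To tighten it, keep n = 2 and take the two-for-one constant, K averaged over the last readings of the three runs: 0.0175 min⁻¹. You then get 40.8% for eta, 67.6% for beta and 92.8% for alpha.

The forecast, reading the slowdown as “something decaying”, gives 42.7%, 67.5% and 91%, and says it rises. Its eta and alpha values stand inside my bracket.

The flask gives 40.9%, 67.7% and 92.9%: it rises, by 52 percentage points.

    L + X ⇌ J, settled at all times (K = 1900 M⁻¹)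
    L + X ⇌ G, settled at all times (K = 18000 M⁻¹)
    D + L → X + E (k = 1.10 M⁻¹ min⁻¹)

In alpha, D + L → X + E ran with 57.6% of the L still free at 50 min, when G stood at 13.4 mM against 0.0185 mM of free X. In eta, the L lost per D reacted by that time was 1.99.

Read alpha at 3.0 h, and the two-for-one constant leaves 0.0301% of the D. The computed flask leaves 0.029%.

The data come from a simulation for substances that don't exist; the scatter is artificial.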